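**Assumptions (stated once):** The target has no stereocenters, so "single enantiomer" is trivially satisfied and no step needs stereocontrol. Olivetolic acid (2,4-dihydroxy-6-pentylbenzoic acid) is taken as commercially available.

## Retrosynthetic overview
- The target is a hindered diaryl ether. Disconnecting the Ar–O–Ar bond gives a ring-A phthalic half-ester acid and a ring-B hydroquinone-type phenol (ortho-disubstituted, electron-rich).
- The ether is formed by the proposed new photo-Cu decarboxylative C–O coupling, where CO2 is lost from the ring-A acid and the phenol supplies the oxygen.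
- The three benzyl groups (ring-A OBn, ring-B OBn and ring-B benzyl ester) are removed together in the last step, which leaves the ring-A methyl ester and the aryl methyl ether untouched.
- No ring is constructed. Both arenes come from olivetolic acid, and the only new ring-B oxygen is installed by Vilsmeier formylation at C5 followed by Dakin oxidation.

## Route

**Step 1**
Reactants: 1 olivetolic acid
Product: 2 benzyl 2,4-dihydroxy-6-pentylbenzoate
Conditions: BnBr, NaHCO3, DMF, 40 °C
Reagents that add atoms: benzyl bromide, BrCc1ccccc1
Why: The carboxylate is alkylated selectively over the phenols under weakly basic SN2 conditions (carboxylate O-benzylation). No stereocenter is formed.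

**Step 2**
Reactants: 2
Product: 3 benzyl 2-hydroxy-4-methoxy-6-pentylbenzoate
Conditions: MeI (1.1 equiv), K2CO3, acetone, reflux
Reagents that add atoms: methyl iodide, CI
Why: The 4-OH is more acidic and accessible than the 2-OH, which is chelated to the ester carbonyl, so Williamson methylation occurs at C4. No stereocenter is formed.

**Step 3**
Reactants: 3
Product: 4 benzyl 2-(benzyloxy)-4-methoxy-6-pentylbenzoate
Conditions: BnBr, K2CO3, KI (cat.), DMF, 60 °C
Reagents that add atoms: benzyl bromide, BrCc1ccccc1
Why: Forcing Williamson benzylation caps the chelated 2-OH. This sets the 2-OBn needed for the final hydrogenolysis and directs the next substitution to C5. No stereocenter is formed.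

**Step 4**
Reactants: 4
Product: 5 benzyl 2-(benzyloxy)-5-formyl-4-methoxy-6-pentylbenzoate
Conditions: POCl3, DMF, 1,2-DCE, 65 °C, then aqueous NaOAc
Reagents that add atoms: N,N-dimethylformamide (formyl source), CN(C)C=O
Why: Vilsmeier–Haack formylation occurs at C5, which is para to 2-OBn and ortho to 4-OMe. The alternative C3 is sandwiched between two alkoxy groups. The ester is twisted out of conjugation and deactivates the ring little. No stereocenter is formed.

**Step 5**
Reactants: 5
Product: 6 benzyl 2-(benzyloxy)-5-hydroxy-4-methoxy-6-pentylbenzoate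
Conditions: (i) mCPBA, CH2Cl2, 0 °C to rt; (ii) K2CO3, MeOH, 0 °C, 15 min
Reagents that add atoms: mCPBA, OOC(=O)c1cccc(Cl)c1 (supplies the phenolic O)
Why: The electron-rich aldehyde, ortho and para to alkoxy groups, undergoes Dakin-type Baeyer–Villiger aryl migration to the aryl formate, which is then cleaved mildly. The hindered benzyl ester survives. No stereocenter is formed.

**Step 6**
Reactants: 1 olivetolic acid
Product: 7 methyl 2,4-dihydroxy-6-pentylbenzoate (methyl olivetolate)
Conditions: TMSCHN2, MeOH/PhMe, 0 °C to rt
Reagents that add atoms: trimethylsilyldiazomethane, C[Si](C)(C)C=[N+]=[N-] (supplies the CH3)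
Why: The acid is methylated selectively (diazomethane-type O-methylation of the carboxylic acid) without touching the phenols. No stereocenter is formed.

**Step 7**
Reactants: 7
Product: 8 methyl 4-(benzyloxy)-2-hydroxy-6-pentylbenzoate
Conditions: BnBr (1.05 equiv), K2CO3, acetone, reflux
Reagents that add atoms: benzyl bromide, BrCc1ccccc1
Why: The 4-OH is selectively benzylated because the 2-OH is chelated to the ester carbonyl (Williamson ether synthesis). No stereocenter is formed.

**Step 8**
Reactants: 8
Product: 9 methyl 4-(benzyloxy)-2-pentyl-6-(trifluoromethanesulfonyloxy)benzoate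
Conditions: Tf2O, pyridine, CH2Cl2, 0 °C
Reagents that add atoms: triflic anhydride, O=S(=O)(OS(=O)(=O)C(F)(F)F)C(F)(F)F
Why: Standard O-triflation of the chelated phenol activates C2 for carbonylation. No stereocenter is formed.

**Step 9**
Reactants: 9
Product: 10 5-(benzyloxy)-2-(methoxycarbonyl)-3-pentylbenzoic acid
Conditions: Pd(OAc)2 (5 mol%), dppf (6 mol%), CO (1 atm), Et3N, DMF/H2O (10:1), 80 °C
Reagents that add atoms: carbon monoxide, [C-]#[O+]; water, O
Why: Pd-catalyzed hydroxycarbonylation of the aryl triflate (Cacchi-type carbonylation) installs the carboxyl that will serve as the traceless coupling handle. It sits ortho to the ester, which favors the next step. No stereocenter is formed.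

**Step 10 (key new step)**
Reactants: 10 (acid, 1.0 equiv) + 6 (phenol, 1.5 equiv)
Product: 11 benzyl 2-(benzyloxy)-5-[5-(benzyloxy)-2-(methoxycarbonyl)-3-pentylphenoxy]-4-methoxy-6-pentylbenzoate
Conditions: Cu(OTf)2 (2.5 equiv), 2,6-lutidine (3 equiv), MeCN, 365 nm LEDs, 25 °C, 20 h
Reagents that add atoms: none
Why: Proposed new method: photoinduced Cu(II)-carboxylate LMCT of an ortho-substituted benzoic acid releases ArCO2•, which loses CO2 to give an aryl radical; this is trapped by a Cu(II)-phenoxide to form Ar–Cu(III)–OAr′, and C–O reductive elimination gives the hindered diaryl ether. It is closest to photo-Cu LMCT decarboxylative hydroxylation and amination of benzoic acids and to Chan–Lam etherification, extended here to phenols as the O-nucleophile. No stereocenter is formed.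

**Step 11**
Reactants: 11
Product: 12 Epiphorellic acid 1
Conditions: H2 (1 atm), 10% Pd/C, EtOAc/MeOH (1:1), rt, 6 h
Reagents that add atoms: none (H2 adds only hydrogen)
Why: Pd-catalyzed hydrogenolysis removes both benzyl ethers and the benzyl ester. The diaryl ether, aryl OMe and methyl ester are stable, and the molecule has no stereocenters to scramble.

## Compound list
1 | olivetolic acid | CCCCCc1cc(O)cc(O)c1C(=O)O | starting material
2 | benzyl 2,4-dihydroxy-6-pentylbenzoate | CCCCCc1cc(O)cc(O)c1C(=O)OCc1ccccc1 | intermediate
3 | benzyl 2-hydroxy-4-methoxy-6-pentylbenzoate | CCCCCc1cc(OC)cc(O)c1C(=O)OCc1ccccc1 | intermediate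
4 | benzyl 2-(benzyloxy)-4-methoxy-6-pentylbenzoate | CCCCCc1cc(OC)cc(OCc2ccccc2)c1C(=O)OCc1ccccc1 | intermediate
5 | benzyl 2-(benzyloxy)-5-formyl-4-methoxy-6-pentylbenzoate | CCCCCc1c(C=O)c(OC)cc(OCc2ccccc2)c1C(=O)OCc1ccccc1 | intermediate
6 | benzyl 2-(benzyloxy)-5-hydroxy-4-methoxy-6-pentylbenzoate | CCCCCc1c(O)c(OC)cc(OCc2ccccc2)c1C(=O)OCc1ccccc1 | intermediate
7 | methyl 2,4-dihydroxy-6-pentylbenzoate | CCCCCc1cc(O)cc(O)c1C(=O)OC | intermediate
8 | methyl 4-(benzyloxy)-2-hydroxy-6-pentylbenzoate | CCCCCc1cc(OCc2ccccc2)cc(O)c1C(=O)OC | intermediate
9 | methyl 4-(benzyloxy)-2-pentyl-6-(triflyloxy)benzoate | CCCCCc1cc(OCc2ccccc2)cc(OS(=O)(=O)C(F)(F)F)c1C(=O)OC | intermediate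
10 | 5-(benzyloxy)-2-(methoxycarbonyl)-3-pentylbenzoic acid | CCCCCc1cc(OCc2ccccc2)cc(C(=O)O)c1C(=O)OC | intermediate
11 | coupled tri-benzyl diaryl ether | CCCCCc1cc(OCc2ccccc2)cc(Oc2c(CCCCC)c(C(=O)OCc3ccccc3)c(OCc3ccccc3)cc2OC)c1C(=O)OC | intermediate
12 | Epiphorellic acid 1 | CCCCCc1cc(O)cc(Oc2c(OC)cc(O)c(C(=O)O)c2CCCCC)c1C(=O)OC | target

## Totals
- Total steps: 11
- Longest linear sequence: 7 (1 → 2 → 3 → 4 → 5 → 6 → 11 → 12, i.e. steps 1–5, 10 and 11)

## Three steps most likely to fail
1. **Step 10 (proposed new step).** The phenol is easily oxidized, and the carboxylate can be captured instead of the phenoxide, giving an aryl ester. That ester can be hydrolyzed back to phenol 8 and recycled.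
   - Fallback: use known chemistry from triflate 9. Convert it to the ArBpin (B2pin2, PdCl2(dppf), KOAc) and then to the aryl(mesityl)iodonium triflate. Arylate the phenoxide of 6 under metal-free diaryliodonium conditions (tBuOK, toluene), then proceed to step 11.
2. **Step 4 (with step 5), regioselective C5 formylation and Dakin oxidation.** Formylation may be sluggish or give C3 or mixed products, and the resulting electron-rich phenol may over-oxidize.
   - Fallback: replace formylation/Dakin with NBS bromination at C5, Miyaura borylation of the hindered bromide (Pd/SPhos, B2pin2), and oxidation of the boronate (NaBO3) to phenol 6.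
3. **Step 9, hydroxycarbonylation of the hindered triflate.** Triflate S–O cleavage to phenol 8 competes.
   - Fallback: carry out the Pd-catalyzed methoxycarbonylation of 9 (CO, MeOH, dppf) to the dimethyl phthalate. Then selectively hydrolyze the less hindered new ester (LiOH, THF/H2O, 0 °C) to give acid 10. The original ester is flanked by pentyl and the new ester, so it is far slower to hydrolyze.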